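**Strategy.** Ring B is closed last among the carbocycles by forming the C9–C10 bond, which joins two fully substituted carbons. The step exploits that C10 is the β-carbon of the ring A enone (C5=C10–C6=O) and that C9 carries the ring C ether oxygen. Cathodic reduction of a C9 N-acyloxyphthalimide expels CO2, and the tertiary α-alkoxy C9 radical adds 6-endo to C10, closing ring B and setting C9, C10 and C5 in one operation. The precursor is the Michael adduct of an enantiopure ring C ester (C13 alkynyl and silyloxymethyl) with β-damascone, carrying a C7 silyl ether, the C8 methyl group and the C9 phthalimide ester.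

Key step: step 12

Remark 1: labdane numbering (C1–C20) is used; TBS = tert-butyldimethylsilyl, TMS = trimethylsilyl.
Remark 2: C16 must be oxygenated and C13 must be set in absolute terms, so ring C cannot come from a levulinate (that would leave a methyl group on C13 and give racemic material); it is built from 2-bromoallyl alcohol, trimethylsilylacetylene and allylmagnesium chloride, with a Sharpless epoxidation fixing C13.
Remark 3: C9 of compounds 15–21 is drawn as the expected 9R epimer; it is a throwaway centre, because step 12 makes it trigonal and both epimers give the same radical.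
Remark 4: the key-step precursor 21 and product 24 are consistent with the target at every stereocentre and needed no correction.

Step 1
Reactants: 1 2-bromoprop-2-en-1-ol; 2 trimethylsilylacetylene
Product: 3 2-methylidene-4-(trimethylsilyl)but-3-yn-1-ol
Conditions: Pd(PPh3)2Cl2 (2 mol%), CuI (4 mol%), iPr2NH, THF, rt
Reagents that add atoms: none
Why: Sonogashira coupling of a vinyl bromide with a terminal alkyne, which tolerates the free allylic alcohol and creates no stereocentre.

Step 2
Reactants: 3 2-methylidene-4-(trimethylsilyl)but-3-yn-1-ol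
Product: 4 (R)-{2-[(trimethylsilyl)ethynyl]oxiran-2-yl}methanol
Conditions: Ti(OiPr)4 (10 mol%), D-(−)-diisopropyl tartrate (12 mol%), tBuOOH, 4 Å MS, CH2Cl2, −20 °C
Reagents that add atoms: tert-butyl hydroperoxide, CC(C)(C)OO
Why: Katsuki–Sharpless asymmetric epoxidation of a 2-substituted allylic alcohol, in which the D-tartrate ligand should deliver oxygen to the face that makes C13 (R) (the facial sense that turns methallyl alcohol into (R)-2-methylglycidol).

Step 3
Reactants: 4 (R)-{2-[(trimethylsilyl)ethynyl]oxiran-2-yl}methanol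
Product: 5 (S)-tert-butyldimethyl({2-[(trimethylsilyl)ethynyl]oxiran-2-yl}methoxy)silane
Conditions: TBSCl, imidazole, CH2Cl2, 0 °C → rt
Reagents that add atoms: tert-butyldimethylsilyl chloride, CC(C)(C)[Si](C)(C)Cl
Why: Silylation of the primary alcohol leaves the epoxide and C13 untouched (the descriptor changes to S only through the priority rules).

Step 4
Reactants: 5 (S)-tert-butyldimethyl({2-[(trimethylsilyl)ethynyl]oxiran-2-yl}methoxy)silane; 6 allylmagnesium chloride
Product: 7 (3R)-3-[(TBS-oxy)methyl]-1-(trimethylsilyl)hept-6-en-1-yn-3-ol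
Conditions: CH2=CHCH2MgCl, THF, −40 → 0 °C; then H2O
Reagents that add atoms: none
Why: SN2 opening of the 2,2-disubstituted epoxide at its CH2 carbon (C12) by the allyl Grignard reagent breaks no bond to C13, so its configuration is retained, and copper is left out to avoid SN2′ attack on the alkynyl epoxide.

Step 5
Reactants: 7 (3R)-3-[(TBS-oxy)methyl]-1-(trimethylsilyl)hept-6-en-1-yn-3-ol
Product: 9 {(5R)-5-[(TBS-oxy)methyl]-5-[(trimethylsilyl)ethynyl]oxolan-2-yl}methanol (both C2 epimers), via terminal epoxide 8 (not isolated)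
Conditions: mCPBA, CH2Cl2, 0 °C → rt; then CSA (10 mol%), rt
Reagents that add atoms: mCPBA, OOC(=O)c1cccc(Cl)c1
Why: Prilezhaev epoxidation of the only alkene, then acid-catalysed 5-exo-tet opening of the epoxide at its more substituted carbon by the tertiary hydroxyl, closes ring C; the new C9 centre forms as a mixture, which is harmless because C9 is made trigonal in steps 8 and 12.

Step 6
Reactants: 9 {(5R)-5-[(TBS-oxy)methyl]-5-[(trimethylsilyl)ethynyl]oxolan-2-yl}methanol
Product: 11 (5R)-5-[(TBS-oxy)methyl]-5-[(trimethylsilyl)ethynyl]oxolane-2-carboxylic acid (both C2 epimers), via aldehyde 10 (not isolated)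
Conditions: TEMPO (20 mol%), PhI(OAc)2, MeCN/H2O (1:1), rt
Reagents that add atoms: water, O
Why: Nitroxyl-catalysed oxidation of the primary alcohol through the aldehyde hydrate to the acid, to which the silyl ether and the silylalkyne are inert.

Step 7
Reactants: 11 (5R)-5-[(TBS-oxy)methyl]-5-[(trimethylsilyl)ethynyl]oxolane-2-carboxylic acid
Product: 12 allyl (5R)-5-[(TBS-oxy)methyl]-5-[(trimethylsilyl)ethynyl]oxolane-2-carboxylate (both C2 epimers)
Conditions: allyl bromide, K2CO3, DMF, rt
Reagents that add atoms: allyl bromide, C=CCBr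
Why: O-alkylation of the carboxylate gives an allyl ester, chosen because zerovalent palladium removes it later without base.

Step 8
Reactants: 12 allyl (5R)-5-[(TBS-oxy)methyl]-5-[(trimethylsilyl)ethynyl]oxolane-2-carboxylate; 13 β-damascone
Product: 16 allyl (2R,5R)-2-[(2R,3Z)-4-(TBS-oxy)-4-(2,6,6-trimethylcyclohex-1-en-1-yl)but-3-en-2-yl]-5-[(TBS-oxy)methyl]-5-[(trimethylsilyl)ethynyl]oxolane-2-carboxylate, via lithium ester enolate 14 (not isolated), via lithium ketone enolate 15 (not isolated)
Conditions: LiN(iPr)2, THF, −78 °C; 13, −78 → −40 °C; TBSOTf, −78 °C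
Reagents that add atoms: tert-butyldimethylsilyl triflate, CC(C)(C)[Si](C)(C)OS(=O)(=O)C(F)(F)F
Why: Michael addition of the lithium ester enolate to the s-cis enone through a lithium-bridged closed transition state, then O-silylation of the resulting Z enolate; the C8–C9 bond should form anti to the pseudoaxial alkynylsilane on ring C with the C8 methyl anti to the ester carbon, giving (8R,9R), and only C8 matters because C9 is erased in step 12 (any C8 epimer is removed by chromatography after step 9).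

Step 9
Reactants: 16 silyl enol ether from step 8
Product: 18 allyl (2R,5R)-2-[(2R,3R)-3-(TBS-oxy)-4-oxo-4-(2,6,6-trimethylcyclohex-1-en-1-yl)butan-2-yl]-5-[(TBS-oxy)methyl]-5-[(trimethylsilyl)ethynyl]oxolane-2-carboxylate, via silyloxy oxirane 17 (not isolated)
Conditions: mCPBA (1.05 equiv), NaHCO3, CH2Cl2, −20 → 0 °C
Reagents that add atoms: mCPBA, OOC(=O)c1cccc(Cl)c1
Why: Rubottom oxidation, in which the peracid epoxidises the electron-rich silyl enol ether on the face away from the quaternary C9 in the conformer that minimises allylic 1,3-strain and a 1,4-silyl shift gives the (7R) silyl ether directly, so no free C7 alkoxide can lactonise onto the C9 ester.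

Step 10
Reactants: 18 allyl ester from step 9
Product: 19 (2R,5R)-2-[(2R,3R)-3-(TBS-oxy)-4-oxo-4-(2,6,6-trimethylcyclohex-1-en-1-yl)butan-2-yl]-5-[(TBS-oxy)methyl]-5-[(trimethylsilyl)ethynyl]oxolane-2-carboxylic acid
Conditions: Pd(PPh3)4 (5 mol%), morpholine, THF, rt
Reagents that add atoms: none
Why: Tsuji–Trost deallylation with zerovalent palladium and morpholine as allyl acceptor frees the hindered acid under neutral conditions that spare the silyl groups and cannot trigger retro-Michael cleavage.

Step 11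
Reactants: 19 acid from step 10; 20 N-hydroxyphthalimide
Product: 21 1,3-dioxoisoindolin-2-yl (2R,5R)-2-[(2R,3R)-3-(TBS-oxy)-4-oxo-4-(2,6,6-trimethylcyclohex-1-en-1-yl)butan-2-yl]-5-[(TBS-oxy)methyl]-5-[(trimethylsilyl)ethynyl]oxolane-2-carboxylate
Conditions: DIC, DMAP (10 mol%), CH2Cl2, rt
Reagents that add atoms: none
Why: Carbodiimide (Steglich-type) esterification with N-hydroxyphthalimide, routine for tertiary acids, gives the redox-active ester.

Step 12
Reactants: 21 N-acyloxyphthalimide from step 11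
Product: 24 (5S,7R,8R,9R,10S,13R)-7β,16-bis(TBS-oxy)-9α,13-epoxy-15-(trimethylsilyl)labd-14-yn-6-one, via C9 radical 22 (not isolated), via zinc C5 enolate 23 (not isolated)
Conditions: carbon (RVC) cathode, Zn anode, nBu4NBF4 (0.1 M), DMA, constant current (2.2 F/mol), rt; then H2O
Reagents that add atoms: none
Why: One-electron reduction of the phthalimide ester, at a potential well short of that needed for the enone, gives a radical anion that loses phthalimide anion and CO2 and leaves the tertiary α-alkoxy radical at C9; this nucleophilic radical adds to C10, the β-carbon of the ring A enone, and the resulting C5 α-keto radical is reduced to the enolate, which is protonated on work-up. The closest known reaction type is the decarboxylative Giese addition of tertiary α-alkoxy radicals from N-acyloxyphthalimides to enones, used here intramolecularly. Ring B closes in the 6-endo-trig mode expected for a 4-oxohex-5-enyl radical, because the 5-exo alternative would send a nucleophilic radical to the enone α-carbon and make a strained cyclopentanone. C10 is set by the chair transition state in which the C8 methyl and C7 silyloxy groups are equatorial, which places the C10 methyl axial; C9 is set in the same chair by the ring C oxygen taking the axial site anti to that methyl with the C11 methylene equatorial (as in 1-oxaspiro[4.5]decanes), and C5 by protonation of the enolate from the α face, the trans-fused ketone also being the thermodynamic epimer. The step needs the radical to cyclise before it is quenched, which is why no hydrogen-atom donor is present and why Zn2+ from the anode is welcome as an activator of the C6 carbonyl.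

Step 13
Reactants: 24 tricyclic ketone from step 12
Product: 25 (5S,6S,7R,8R,9R,10S,13R)-7β,16-bis(TBS-oxy)-9α,13-epoxy-15-(trimethylsilyl)labd-14-yn-6β-ol
Conditions: NaBH4, MeOH/THF (1:1), 0 °C → rt; then H2O
Reagents that add atoms: none
Why: Hydride reduction in which the β face of C6 is blocked by the axial C19 and C20 methyl groups, so hydride enters from the α face and gives the axial 6β alcohol (6S).

Step 14
Reactants: 25 6β-alcohol from step 13
Product: 26 (5S,6S,7R,8R,9R,10S,13R)-6β-acetoxy-7β,16-bis(TBS-oxy)-9α,13-epoxy-15-(trimethylsilyl)labd-14-yne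
Conditions: Ac2O, DMAP, Et3N, CH2Cl2, 40 °C
Reagents that add atoms: acetic anhydride, CC(=O)OC(C)=O
Why: DMAP-catalysed acylation of the hindered axial alcohol, which is the only free hydroxyl in the molecule.

Step 15
Reactants: 26 acetate from step 14
Product: 27 (13R)-6β-acetoxy-9α,13-epoxylabd-14-yne-7β,16-diol
Conditions: Bu4NF, AcOH (1:1), THF, 0 °C → rt
Reagents that add atoms: none
Why: Fluoride cleaves the two O–Si bonds and the alkyne C–Si bond, and acetic acid buffers the medium so that the C7 alkoxide is protonated before the neighbouring acetate can migrate.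

Step 16
Reactants: 27 alkynediol from step 15
Product: 28 (13R)-6β-acetoxy-9α,13:15,16-diepoxylabd-14-en-7β-ol
Conditions: W(CO)6 (25 mol%), Et3N, THF, hν (350 nm), 55 °C
Reagents that add atoms: none
Why: Tungsten-vinylidene cycloisomerisation of a but-3-yn-1-ol, in which the C16 hydroxyl adds to the carbene carbon C15 and closes ring D as the 2,3-dihydrofuran without touching C13.

Step 17
Reactants: 28 dihydrofuran alcohol from step 16
Product: 29 (5S,6S,8S,9R,10S,13R)-6β-acetoxy-9α,13:15,16-diepoxylabd-14-en-7-one (CNP0224709.1)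
Conditions: Dess–Martin periodinane, NaHCO3, CH2Cl2, 0 °C → rt
Reagents that add atoms: none
Why: Dess–Martin oxidation of the only remaining hydroxyl under buffered, non-basic conditions that spare the enol ether and do not epimerise C6 or C8 next to the new ketone.

**Compound list**

1 | 2-bromoprop-2-en-1-ol | OCC(Br)=C | starting material
2 | trimethylsilylacetylene | C#C[Si](C)(C)C | starting material
3 | 2-methylidene-4-(trimethylsilyl)but-3-yn-1-ol | OCC(=C)C#C[Si](C)(C)C | intermediate
4 | (R)-{2-[(trimethylsilyl)ethynyl]oxiran-2-yl}methanol | OC[C@@]1(CO1)C#C[Si](C)(C)C | intermediate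
5 | (S)-tert-butyldimethyl({2-[(trimethylsilyl)ethynyl]oxiran-2-yl}methoxy)silane | CC(C)(C)[Si](C)(C)OC[C@@]1(CO1)C#C[Si](C)(C)C | intermediate
6 | allylmagnesium chloride | C=CC[Mg]Cl | starting material
7 | (3R)-3-[(TBS-oxy)methyl]-1-(trimethylsilyl)hept-6-en-1-yn-3-ol | C=CCC[C@](O)(CO[Si](C)(C)C(C)(C)C)C#C[Si](C)(C)C | intermediate
8 | (3R)-3-[(TBS-oxy)methyl]-5-(oxiran-2-yl)-1-(trimethylsilyl)pent-1-yn-3-ol, both epoxide epimers | C1OC1CC[C@](O)(CO[Si](C)(C)C(C)(C)C)C#C[Si](C)(C)C | intermediate (not isolated)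
9 | {(5R)-5-[(TBS-oxy)methyl]-5-[(trimethylsilyl)ethynyl]oxolan-2-yl}methanol, both C2 epimers | OCC1CC[C@](CO[Si](C)(C)C(C)(C)C)(C#C[Si](C)(C)C)O1 | intermediate
10 | (5R)-5-[(TBS-oxy)methyl]-5-[(trimethylsilyl)ethynyl]oxolane-2-carbaldehyde | O=CC1CC[C@](CO[Si](C)(C)C(C)(C)C)(C#C[Si](C)(C)C)O1 | intermediate (not isolated)
11 | (5R)-5-[(TBS-oxy)methyl]-5-[(trimethylsilyl)ethynyl]oxolane-2-carboxylic acid, both C2 epimers | OC(=O)C1CC[C@](CO[Si](C)(C)C(C)(C)C)(C#C[Si](C)(C)C)O1 | intermediate
12 | allyl (5R)-5-[(TBS-oxy)methyl]-5-[(trimethylsilyl)ethynyl]oxolane-2-carboxylate, both C2 epimers | C=CCOC(=O)C1CC[C@](CO[Si](C)(C)C(C)(C)C)(C#C[Si](C)(C)C)O1 | intermediate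
13 | β-damascone | C/C=C/C(=O)C1=C(C)CCCC1(C)C | starting material
14 | lithium ester enolate of 12 | [Li]OC(OCC=C)=C1CC[C@](CO[Si](C)(C)C(C)(C)C)(C#C[Si](C)(C)C)O1 | intermediate (not isolated)
15 | lithium (Z)-enolate of the Michael adduct (8R,9R,13R) | CC1=C(/C(O[Li])=C/[C@@H](C)[C@@]2(C(=O)OCC=C)CC[C@](CO[Si](C)(C)C(C)(C)C)(C#C[Si](C)(C)C)O2)C(C)(C)CCC1 | intermediate (not isolated)
16 | allyl (2R,5R)-2-[(2R,3Z)-4-(TBS-oxy)-4-(2,6,6-trimethylcyclohex-1-en-1-yl)but-3-en-2-yl]-5-[(TBS-oxy)methyl]-5-[(trimethylsilyl)ethynyl]oxolane-2-carboxylate | CC1=C(/C(O[Si](C)(C)C(C)(C)C)=C/[C@@H](C)[C@@]2(C(=O)OCC=C)CC[C@](CO[Si](C)(C)C(C)(C)C)(C#C[Si](C)(C)C)O2)C(C)(C)CCC1 | intermediate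
17 | 2-(TBS-oxy)oxirane formed from 16 at C6–C7 | CC1=C([C@@]2(O[Si](C)(C)C(C)(C)C)O[C@@H]2[C@@H](C)[C@@]3(C(=O)OCC=C)CC[C@](CO[Si](C)(C)C(C)(C)C)(C#C[Si](C)(C)C)O3)C(C)(C)CCC1 | intermediate (not isolated)
18 | allyl (2R,5R)-2-[(2R,3R)-3-(TBS-oxy)-4-oxo-4-(2,6,6-trimethylcyclohex-1-en-1-yl)butan-2-yl]-5-[(TBS-oxy)methyl]-5-[(trimethylsilyl)ethynyl]oxolane-2-carboxylate | CC1=C(C(=O)[C@H](O[Si](C)(C)C(C)(C)C)[C@@H](C)[C@@]2(C(=O)OCC=C)CC[C@](CO[Si](C)(C)C(C)(C)C)(C#C[Si](C)(C)C)O2)C(C)(C)CCC1 | intermediate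
19 | carboxylic acid corresponding to 18 | CC1=C(C(=O)[C@H](O[Si](C)(C)C(C)(C)C)[C@@H](C)[C@@]2(C(=O)O)CC[C@](CO[Si](C)(C)C(C)(C)C)(C#C[Si](C)(C)C)O2)C(C)(C)CCC1 | intermediate
20 | N-hydroxyphthalimide | ON1C(=O)c2ccccc2C1=O | starting material
21 | 1,3-dioxoisoindolin-2-yl ester of 19 (key-step precursor; 7R,8R,9R,13R) | CC1=C(C(=O)[C@H](O[Si](C)(C)C(C)(C)C)[C@@H](C)[C@@]2(C(=O)ON3C(=O)c4ccccc4C3=O)CC[C@](CO[Si](C)(C)C(C)(C)C)(C#C[Si](C)(C)C)O2)C(C)(C)CCC1 | intermediate
22 | C9 tertiary α-alkoxy radical from 21 | CC1=C(C(=O)[C@H](O[Si](C)(C)C(C)(C)C)[C@@H](C)[C]2CC[C@](CO[Si](C)(C)C(C)(C)C)(C#C[Si](C)(C)C)O2)C(C)(C)CCC1 | intermediate (not isolated)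
23 | zinc C5(6)-enolate of 24, drawn as the anion | [O-]C=1[C@H](O[Si](C)(C)C(C)(C)C)[C@@H](C)[C@]2(CC[C@](CO[Si](C)(C)C(C)(C)C)(C#C[Si](C)(C)C)O2)[C@@]2(C)CCCC(C)(C)C=12 | intermediate (not isolated)
24 | (5S,7R,8R,9R,10S,13R)-7β,16-bis(TBS-oxy)-9α,13-epoxy-15-(trimethylsilyl)labd-14-yn-6-one (key-step product) | O=C1[C@H](O[Si](C)(C)C(C)(C)C)[C@@H](C)[C@]2(CC[C@](CO[Si](C)(C)C(C)(C)C)(C#C[Si](C)(C)C)O2)[C@@]2(C)CCCC(C)(C)[C@H]12 | intermediate
25 | (5S,6S,7R,8R,9R,10S,13R)-7β,16-bis(TBS-oxy)-9α,13-epoxy-15-(trimethylsilyl)labd-14-yn-6β-ol | O[C@@H]1[C@H](O[Si](C)(C)C(C)(C)C)[C@@H](C)[C@]2(CC[C@](CO[Si](C)(C)C(C)(C)C)(C#C[Si](C)(C)C)O2)[C@@]2(C)CCCC(C)(C)[C@H]12 | intermediate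
26 | 6β-acetate of 25 | CC(=O)O[C@@H]1[C@H](O[Si](C)(C)C(C)(C)C)[C@@H](C)[C@]2(CC[C@](CO[Si](C)(C)C(C)(C)C)(C#C[Si](C)(C)C)O2)[C@@]2(C)CCCC(C)(C)[C@H]12 | intermediate
27 | (13R)-6β-acetoxy-9α,13-epoxylabd-14-yne-7β,16-diol | CC(=O)O[C@@H]1[C@H](O)[C@@H](C)[C@]2(CC[C@](CO)(C#C)O2)[C@@]2(C)CCCC(C)(C)[C@H]12 | intermediate
28 | (13R)-6β-acetoxy-9α,13:15,16-diepoxylabd-14-en-7β-ol | CC(=O)O[C@@H]1[C@H](O)[C@@H](C)[C@]2(CC[C@]3(C=COC3)O2)[C@@]2(C)CCCC(C)(C)[C@H]12 | intermediate
29 | (5S,6S,8S,9R,10S,13R)-6β-acetoxy-9α,13:15,16-diepoxylabd-14-en-7-one (CNP0224709.1) | CC(=O)O[C@@H]1C(=O)[C@@H](C)[C@]2(CC[C@]3(C=COC3)O2)[C@@]2(C)CCCC(C)(C)[C@H]12 | target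

**Step count and risks**

Total step count: 17. Longest linear sequence: 17 steps (1 → 29); β-damascone and N-hydroxyphthalimide enter as single reagents.

Steps most likely to fail:

1. Step 12. The C9 radical must add to a tetrasubstituted, twisted enone carbon; it may instead be reduced or pick up hydrogen before it cyclises, or close through the chair that puts C11 axial. The fallback sets out from acid 19 and returns at 24; it replaces the reductive process by a chain group transfer that needs neither reductant nor hydrogen donor. Acid 19 is condensed with N-hydroxypyridine-2-thione (DIC, DMAP, CH2Cl2, dark) to the Barton ester (O-acyl thiohydroxamate) F1. Visible-light irradiation of a dilute PhCF3 solution starts a chain in which the C9 radical cyclises and the C5 α-keto radical takes the 2-pyridylthio group from a second molecule of the ester, giving the 5-(pyridin-2-ylthio) ketone F2. SmI2 (THF/MeOH, −78 °C) then cleaves the weak C5–S bond in preference to the C7–O bond, and protonation of the samarium enolate gives 24.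

2. Step 8. The relay of configuration from C13 to C8 through the temporary C9 centre may be weak (addition on both faces of the enolate), and proton transfer from the γ-methyl group of the enone may compete with conjugate addition. The fallback sets out from ester 12 and returns at 16; it sets C8 by a catalyst instead of by C13. 1-Propynylmagnesium bromide adds to β-cyclocitral to give the carbinol 1-(2,6,6-trimethylcyclohex-1-en-1-yl)but-2-yn-1-ol F3, which MnO2 oxidises to the ynone F4. The lithium enolate of 12 adds to this ynone and, after equilibration with catalytic iodine, gives the (E)-enone F5, in which C8 is trigonal. Copper hydride 1,4-reduction (Cu(OAc)2, DTBM-SEGPHOS, (EtO)2MeSiH, toluene/tBuOH), with the ligand enantiomer chosen by experiment for the (8R) product, gives the saturated ketone F6. LiN(iPr)2 followed by TBSOTf converts it into 16, together with its C9 epimer, which converges in step 12.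

3. Step 16. With O7 free, the amine base at 55 °C may move the acetyl group from O6 to O7. The fallback sets out from 26 and returns at 28; it keeps O7 silylated until ring D is closed. Bu4NF/AcOH at 0 °C removes only the primary silyl ether and the alkynylsilane and gives the 7-silyl ether alkynol F7. The tungsten-catalysed cycloisomerisation is run on this compound and gives the silylated dihydrofuran F8. Buffered Bu4NF at room temperature then frees O7, giving 28 directly before the oxidation.

Further compounds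
F1 | step 12 | 2-thioxopyridin-1(2H)-yl ester of 19 (Barton ester) | CC1=C(C(=O)[C@H](O[Si](C)(C)C(C)(C)C)[C@@H](C)[C@@]2(C(=O)ON3C=CC=CC3=S)CC[C@](CO[Si](C)(C)C(C)(C)C)(C#C[Si](C)(C)C)O2)C(C)(C)CCC1
F2 | step 12 | (7R,8R,9R,10R,13R)-7β,16-bis(TBS-oxy)-9α,13-epoxy-5-(pyridin-2-ylthio)-15-(trimethylsilyl)labd-14-yn-6-one, C5 configuration immaterial | O=C1[C@H](O[Si](C)(C)C(C)(C)C)[C@@H](C)[C@]2(CC[C@](CO[Si](C)(C)C(C)(C)C)(C#C[Si](C)(C)C)O2)[C@@]2(C)CCCC(C)(C)C12Sc1ccccn1
F3 | step 8 | 1-(2,6,6-trimethylcyclohex-1-en-1-yl)but-2-yn-1-ol, racemic | CC#CC(O)C1=C(C)CCCC1(C)C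
F4 | step 8 | 1-(2,6,6-trimethylcyclohex-1-en-1-yl)but-2-yn-1-one | CC#CC(=O)C1=C(C)CCCC1(C)C
F5 | step 8 | allyl (5R)-5-[(TBS-oxy)methyl]-2-[(2E)-4-oxo-4-(2,6,6-trimethylcyclohex-1-en-1-yl)but-2-en-2-yl]-5-[(trimethylsilyl)ethynyl]oxolane-2-carboxylate, both C2 epimers | CC1=C(C(=O)/C=C(\C)C2(C(=O)OCC=C)CC[C@](CO[Si](C)(C)C(C)(C)C)(C#C[Si](C)(C)C)O2)C(C)(C)CCC1
F6 | step 8 | allyl (5R)-5-[(TBS-oxy)methyl]-2-[(2R)-4-oxo-4-(2,6,6-trimethylcyclohex-1-en-1-yl)butan-2-yl]-5-[(trimethylsilyl)ethynyl]oxolane-2-carboxylate, both C2 epimers | CC1=C(C(=O)C[C@@H](C)C2(C(=O)OCC=C)CC[C@](CO[Si](C)(C)C(C)(C)C)(C#C[Si](C)(C)C)O2)C(C)(C)CCC1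
F7 | step 16 | (13R)-6β-acetoxy-7β-(TBS-oxy)-9α,13-epoxylabd-14-yn-16-ol | CC(=O)O[C@@H]1[C@H](O[Si](C)(C)C(C)(C)C)[C@@H](C)[C@]2(CC[C@](CO)(C#C)O2)[C@@]2(C)CCCC(C)(C)[C@H]12
F8 | step 16 | (13R)-6β-acetoxy-7β-(TBS-oxy)-9α,13:15,16-diepoxylabd-14-ene | CC(=O)O[C@@H]1[C@H](O[Si](C)(C)C(C)(C)C)[C@@H](C)[C@]2(CC[C@]3(C=COC3)O2)[C@@]2(C)CCCC(C)(C)[C@H]12
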